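Retrosynthetic cuts, in order: the C6 ester; the epoxide oxygen on C8=C14; the two hydroxyls on C9 and C10; then C1–C5 together with C1–C10, which takes the single carbon C1 out of the seven-membered ring and leaves a benzene ring; last C3–C4 (allyl).
Forward: m-cresol → ortho-acyl phenol → tertiary carbinol C4 → silylene bridge → α-methyl α-diazoketone → Buchner ring expansion (five-membered ring closed by C1–C5, benzene ring enlarged to the seven-membered ring) → removal of the C2 carbonyl → work on the three ring double bonds.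
Enabling feature: the ring C5–C6–C7–C8–C9–C10 is a benzene ring and C1 is a carbene carbon. O6 and the C8 branch (C14) sit 1,3 as in m-cresol, and the ring expansion leaves double bonds at C5=C6, C7=C8 and C9=C10, where the target needs oxygen or an alkene. O4 and O6 are 1,3-related through C4–C5–C6, so one silylene can bridge them.
Stereochemistry: C4 by reagent control (chiral allylsilane); C1 from C4 through the bridging ring in the key step; C5 by protonation inside that ring; C9/C10 by OsO4 anti to the C1 methyl; C6 by hydride delivery from the C4 hydroxyl; C8 by epoxidation directed by the C9 hydroxyl.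

Key step: step 6

Assumption: the (S,S)-allylsilane is taken to add allyl to the face of ketone 4 that gives the (R)-carbinol 6; if the sense is the opposite, its enantiomer is used and nothing else changes.
Numbering for bicyclic compounds (daucane): C1 quaternary ring-fusion carbon (CH3 = C15), C2 and C3 ring CH2, C4 carbinol carbon carrying isopropyl, C5 ring-fusion CH, C6 ester carbon, C7 CH2, C8 spiro carbon (C14 on it), C9 and C10 carbinol carbons. β is the face of the C1 methyl. Target: 1β-CH3, 4β-OH, 5α-H, 6α-ester, 8α-epoxide oxygen, 9α-OH, 10α-OH.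

Step 1
Reactants: 1 m-cresol; 2 isobutyryl chloride
Product: 4 1-(2-hydroxy-4-methylphenyl)-2-methylpropan-1-one, via m-tolyl isobutyrate 3 (not isolated)
Conditions: neat, 60 °C; then AlCl3 (1.5 equiv), 140 °C; aq. HCl work-up
Reagents that add atoms: none
Why: O-acylation followed by the Fries rearrangement should give the chelated ortho-hydroxy ketone, which is favoured at high temperature, at the open ortho position para to the ring methyl; no stereocenter is formed.

Step 2
Reactants: 4 1-(2-hydroxy-4-methylphenyl)-2-methylpropan-1-one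
Product: 6 2-[(3R)-3-hydroxy-2-methylhex-5-en-3-yl]-5-methylphenol, via aryloxysilane 5 (not isolated)
Conditions: (S,S)-allylsilane (1.5 equiv), CH2Cl2, 23 °C; then 1 M aq. HCl, 0 °C, brief
Reagents that add atoms: (3aS,7aS)-1,3-bis(4-bromobenzyl)-2-chloro-2-(prop-2-en-1-yl)octahydro-1H-1,3,2-benzodiazasilole, C=CC[Si]1(Cl)N(Cc2ccc(Br)cc2)[C@H]2CCCC[C@@H]2N1Cc1ccc(Br)cc1
Why: Enantioselective allylation of a 2-hydroxyaryl ketone with a strained chiral allylchlorosilane, in which the phenol displaces chloride at silicon and the allyl group is delivered inside the aryloxysilane through a closed six-membered transition state, so the diamine backbone selects the ketone face and sets C4 as R.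

Step 3
Reactants: 6 2-[(3R)-3-hydroxy-2-methylhex-5-en-3-yl]-5-methylphenol
Product: 7 (4R)-2,2-di-tert-butyl-7-methyl-4-(propan-2-yl)-4-(prop-2-en-1-yl)-4H-1,3,2-benzodioxasiline
Conditions: tBu2Si(OTf)2, 2,6-lutidine, CH2Cl2, 0 → 23 °C
Reagents that add atoms: di-tert-butylsilyl bis(trifluoromethanesulfonate), CC(C)(C)[Si](OS(=O)(=O)C(F)(F)F)(OS(=O)(=O)C(F)(F)F)C(C)(C)C
Why: Silylene formation, in which the phenol is silylated first and the tertiary hydroxyl closes the six-membered ring intramolecularly under non-acidic conditions, should avoid ortho-quinone methide formation and leave O4 tied to the future O6 by weakly basic silyl ether oxygens.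

Step 4
Reactants: 7 (4R)-silylene allyl compound
Product: 9 2-[(4R)-2,2-di-tert-butyl-7-methyl-4-(propan-2-yl)-4H-1,3,2-benzodioxasilin-4-yl]acetic acid, via aldehyde 8 (not isolated)
Conditions: O3, CH2Cl2/MeOH, −78 °C; Me2S; then NaClO2, NaH2PO4, 2-methyl-2-butene, tBuOH/H2O, 0 → 23 °C
Reagents that add atoms: ozone, [O-][O+]=O; sodium chlorite, [Na+].[O-]Cl=O
Why: Ozonolysis of the terminal alkene, which reacts far faster than the arene, followed by Pinnick oxidation of the aldehyde should give the acid with the silylene intact under the buffered chlorite.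

Step 5
Reactants: 9 silylene acetic acid
Product: 11 1-[(4R)-2,2-di-tert-butyl-7-methyl-4-(propan-2-yl)-4H-1,3,2-benzodioxasilin-4-yl]-3-diazobutan-2-one, via mixed anhydride 10 (not isolated)
Conditions: iBuOCOCl, Et3N, THF, −15 °C; then CH3CHN2 in Et2O (from N-ethyl-N-nitrosourea, aq. KOH), −15 → 0 °C
Reagents that add atoms: diazoethane, CC=[N+]=[N-]
Why: Acylation of a diazoalkane by a mixed carbonic anhydride (Arndt–Eistert-type acylation) should give the α-methyl α-diazoketone without acid, the carbonate leaving group taking up the proton of the diazonium intermediate.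

Step 6
Reactants: 11 α-methyl α-diazoketone
Product: 13 4β,6-(di-tert-butylsilanediyldioxy)dauca-5,7,9-trien-2-one, via norcaradiene 12 (not isolated)
Conditions: Rh2(OAc)4 (1 mol %), CH2Cl2, 40 °C, slow addition of 11
Reagents that add atoms: none
Why: Intramolecular Buchner reaction: Rh2(OAc)4 turns the diazoketone into an electrophilic rhodium carbene at C1, which adds across the aromatic C5–C10 bond to give norcaradiene 12, and disrotatory six-electron opening of the cyclopropane bond C5–C10 then gives the cycloheptatriene. The closest known reaction type is the dirhodium- or copper-catalysed aromatic addition of 2-diazo-5-arylpentan-3-ones to 8a-methyl dihydroazulenones. The five-membered ring closes 5-exo by attack of C1 on the ipso carbon C5 within a (2+1) cycloaddition, and the seven-membered ring arises by electrocyclic ring expansion of the six-membered ring. The one lasting new stereocenter, C1, is controlled by C4: in 12 the dioxasiline ring (O4 and C6) and the cyclopropane (C10) must lie on opposite faces of the new five-membered ring, so the C1 methyl ends up cis to O4 and trans to isopropyl. Site selectivity for C5–C10 over C5–C6 is secured because C6 carries the ring oxygen; chemoselectivity over 1,2-hydride shift and insertion into the isopropyl C–H bond is expected from the electron-rich arene, the acetate ligands and the hindered, weakly basic silyl ether oxygens, which should not form oxonium ylides.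

Step 7
Reactants: 13 silylene-bridged trienone
Product: 15 4β,6-(di-tert-butylsilanediyldioxy)dauca-5,7,9-triene, via N-silyl hydrazone 14 (not isolated)
Conditions: TBSNHNHTBS, Sc(OTf)3 (1 mol %), CHCl3, 55 °C; then KOtBu, tBuOH, DMSO, 23 → 80 °C
Reagents that add atoms: none
Why: The silyl-hydrazone variant of the Wolff–Kishner reduction should remove the C2 carbonyl, which served only to stabilise the carbene, without acid, and with the acceptor on C1 gone the compound should sit in the cycloheptatriene form needed next.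

Step 8
Reactants: 15 silylene-bridged triene
Product: 16 4β-hydroxydauca-7,9-dien-6-one (5α-H)
Conditions: HF·pyridine, pyridine/THF, 0 → 23 °C
Reagents that add atoms: none
Why: Protodesilylation of the cyclic silyl enol ether, in which C5 is protonated while the six-membered ring is still closed so that C6 stays cis to O4, should set C5 as 5α-H, and this is also the expected equilibrium epimer of the β-hydroxy ketone (hydrogen bond from the C4 hydroxyl to the C6 carbonyl, C6 trans to isopropyl).

Step 9
Reactants: 16 hydroxy dienone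
Product: 17 4β,9α,10α-trihydroxydauc-7-en-6-one
Conditions: OsO4 (2 mol %), NMO (1.5 equiv), acetone/H2O, 0 → 23 °C
Reagents that add atoms: N-methylmorpholine N-oxide, C[N+]1([O-])CCOCC1; water, O (oxygen relayed through OsO4)
Why: Upjohn dihydroxylation should take the electron-richer distal double bond C9=C10 of the dienone, not the deactivated C7=C8, and from the α face opposite the adjacent C1 methyl, setting C9 and C10 as a cis diol.

Step 10
Reactants: 17 trihydroxy enone
Product: 18 4β-hydroxy-9α,10α-(isopropylidenedioxy)dauc-7-en-6-one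
Conditions: Me2C(OMe)2, PPTS (cat.), CH2Cl2, 23 °C
Reagents that add atoms: 2,2-dimethoxypropane, COC(C)(C)OC
Why: Acid-catalysed transketalization should engage only the cis-1,2-diol as a five-membered dioxolane and leave the tertiary C4 hydroxyl free.

Step 11
Reactants: 18 enone acetonide
Product: 20 4β-hydroxy-9α,10α-(isopropylidenedioxy)dauc-8(14)-en-6-one, via dilithium dienolate 19 (not isolated)
Conditions: LiN(iPr)2 (3.5 equiv), THF/DMPU, −78 → −40 °C; then AcOH, −78 °C
Reagents that add atoms: none
Why: Base-induced deconjugation, in which the first equivalent of base forms the C4 alkoxide that shields the already hindered C5–H, so that deprotonation should occur at the exposed C14 methyl to give the extended dienolate, whose kinetic protonation at C7 gives the β,γ-unsaturated ketone with the exocyclic C8=C14 bond.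

Step 12
Reactants: 20 exocyclic-alkene ketone
Product: 21 9α,10α-(isopropylidenedioxy)dauc-8(14)-ene-4β,6α-diol
Conditions: Me4NBH(OAc)3 (5 equiv), MeCN/AcOH, −30 °C
Reagents that add atoms: none
Why: Hydroxyl-directed reduction (Evans–Saksena), in which the C4 hydroxyl exchanges onto boron and delivers hydride to the β face of the C6 carbonyl through a six-membered transition state, should set C6 as the 6α alcohol.

Step 13
Reactants: 21 4β,6α-diol; 22 isovaleryl chloride
Product: 23 4β-hydroxy-9α,10α-(isopropylidenedioxy)dauc-8(14)-en-6α-yl 3-methylbutanoate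
Conditions: pyridine, DMAP (cat.), CH2Cl2, 0 °C
Reagents that add atoms: none
Why: DMAP-catalysed acylation with the acid chloride should esterify only the secondary C6 hydroxyl, the tertiary C4 hydroxyl being unreactive under these conditions.

Step 14
Reactants: 23 ester acetonide
Product: 24 4β,9α,10α-trihydroxydauc-8(14)-en-6α-yl 3-methylbutanoate
Conditions: AcOH/H2O (4:1), 40 °C
Reagents that add atoms: none
Why: Acid-catalysed ketal hydrolysis in aqueous acetic acid should free the 9,10-diol without touching the ester, the tertiary alcohol or the exocyclic alkene.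

Step 15
Reactants: 24 triol ester
Product: 25 8α,14-epoxy-4β,9α,10α-trihydroxydaucan-6α-yl 3-methylbutanoate (target)
Conditions: VO(acac)2 (5 mol %), tBuOOH, CH2Cl2, 0 °C
Reagents that add atoms: tert-butyl hydroperoxide, CC(C)(C)OO
Why: Vanadium-catalysed hydroxyl-directed epoxidation, in which the allylic 9α-hydroxyl (helped by the homoallylic 10α-hydroxyl) binds the metal peroxide and delivers oxygen to the α face of the only alkene, should set C8 with the epoxide oxygen cis to the C9 hydroxyl.

Compound list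
1 | m-cresol (3-methylphenol) | Cc1cccc(O)c1 | starting material
2 | isobutyryl chloride (2-methylpropanoyl chloride) | CC(C)C(Cl)=O | starting material
3 | m-tolyl isobutyrate (3-methylphenyl 2-methylpropanoate) | CC(C)C(=O)Oc1cccc(C)c1 | intermediate
4 | 1-(2-hydroxy-4-methylphenyl)-2-methylpropan-1-one | CC(C)C(=O)c1ccc(C)cc1O | intermediate
5 | aryloxysilane: the allylsilane with chloride replaced by the phenoxide of 4 (ketone still free) | C=CC[Si]1(Oc2cc(C)ccc2C(=O)C(C)C)N(Cc2ccc(Br)cc2)[C@H]2CCCC[C@@H]2N1Cc1ccc(Br)cc1 | intermediate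
6 | 2-[(3R)-3-hydroxy-2-methylhex-5-en-3-yl]-5-methylphenol | C=CC[C@@](O)(C(C)C)c1ccc(C)cc1O | intermediate
7 | (4R)-2,2-di-tert-butyl-7-methyl-4-(propan-2-yl)-4-(prop-2-en-1-yl)-4H-1,3,2-benzodioxasiline | C=CC[C@]1(C(C)C)O[Si](C(C)(C)C)(C(C)(C)C)Oc2cc(C)ccc21 | intermediate
8 | 2-[(4R)-2,2-di-tert-butyl-7-methyl-4-(propan-2-yl)-4H-1,3,2-benzodioxasilin-4-yl]acetaldehyde | O=CC[C@]1(C(C)C)O[Si](C(C)(C)C)(C(C)(C)C)Oc2cc(C)ccc21 | intermediate
9 | 2-[(4R)-2,2-di-tert-butyl-7-methyl-4-(propan-2-yl)-4H-1,3,2-benzodioxasilin-4-yl]acetic acid | OC(=O)C[C@]1(C(C)C)O[Si](C(C)(C)C)(C(C)(C)C)Oc2cc(C)ccc21 | intermediate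
10 | mixed anhydride of 9 with isobutyl hydrogen carbonate | CC(C)COC(=O)OC(=O)C[C@]1(C(C)C)O[Si](C(C)(C)C)(C(C)(C)C)Oc2cc(C)ccc21 | intermediate
11 | 1-[(4R)-2,2-di-tert-butyl-7-methyl-4-(propan-2-yl)-4H-1,3,2-benzodioxasilin-4-yl]-3-diazobutan-2-one | CC(=[N+]=[N-])C(=O)C[C@]1(C(C)C)O[Si](C(C)(C)C)(C(C)(C)C)Oc2cc(C)ccc21 | intermediate
12 | norcaradiene valence tautomer of 13 (cyclopropane C1–C5–C10, diene C6=C7 and C8=C9) | C[C@]12C(=O)C[C@](C(C)C)(O[Si](C(C)(C)C)(C(C)(C)C)O3)[C@]14C3=CC(C)=C[C@H]24 | intermediate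
13 | 4β,6-(di-tert-butylsilanediyldioxy)dauca-5,7,9-trien-2-one (1β-CH3, 4α-isopropyl) | C[C@]12C(=O)C[C@](C(C)C)(O[Si](C(C)(C)C)(C(C)(C)C)O3)C1=C3C=C(C)C=C2 | intermediate
14 | N-(tert-butyldimethylsilyl)hydrazone of 13 at C2 | C[C@]12C(=NN[Si](C)(C)C(C)(C)C)C[C@](C(C)C)(O[Si](C(C)(C)C)(C(C)(C)C)O3)C1=C3C=C(C)C=C2 | intermediate
15 | 4β,6-(di-tert-butylsilanediyldioxy)dauca-5,7,9-triene | C[C@]12CC[C@](C(C)C)(O[Si](C(C)(C)C)(C(C)(C)C)O3)C1=C3C=C(C)C=C2 | intermediate
16 | 4β-hydroxydauca-7,9-dien-6-one (5α-H) | O=C1C=C(C)C=C[C@@]2(C)CC[C@@](O)(C(C)C)[C@H]12 | intermediate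
17 | 4β,9α,10α-trihydroxydauc-7-en-6-one | O=C1C=C(C)[C@@H](O)[C@@H](O)[C@@]2(C)CC[C@@](O)(C(C)C)[C@H]12 | intermediate
18 | 4β-hydroxy-9α,10α-(isopropylidenedioxy)dauc-7-en-6-one | O=C1C=C(C)[C@H]3OC(C)(C)O[C@H]3[C@@]2(C)CC[C@@](O)(C(C)C)[C@H]12 | intermediate
19 | dilithium C4-alkoxide 6,8(14)-dienolate of 18 | [Li+].[Li+].[O-]C1=CC(=C)[C@H]3OC(C)(C)O[C@H]3[C@@]2(C)CC[C@@]([O-])(C(C)C)[C@H]12 | intermediate
20 | 4β-hydroxy-9α,10α-(isopropylidenedioxy)dauc-8(14)-en-6-one | O=C1CC(=C)[C@H]3OC(C)(C)O[C@H]3[C@@]2(C)CC[C@@](O)(C(C)C)[C@H]12 | intermediate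
21 | 9α,10α-(isopropylidenedioxy)dauc-8(14)-ene-4β,6α-diol | O[C@H]1CC(=C)[C@H]3OC(C)(C)O[C@H]3[C@@]2(C)CC[C@@](O)(C(C)C)[C@H]12 | intermediate
22 | isovaleryl chloride (3-methylbutanoyl chloride) | CC(C)CC(Cl)=O | starting material
23 | 4β-hydroxy-9α,10α-(isopropylidenedioxy)dauc-8(14)-en-6α-yl 3-methylbutanoate | CC(C)CC(=O)O[C@H]1CC(=C)[C@H]3OC(C)(C)O[C@H]3[C@@]2(C)CC[C@@](O)(C(C)C)[C@H]12 | intermediate
24 | 4β,9α,10α-trihydroxydauc-8(14)-en-6α-yl 3-methylbutanoate | CC(C)CC(=O)O[C@H]1CC(=C)[C@@H](O)[C@@H](O)[C@@]2(C)CC[C@@](O)(C(C)C)[C@H]12 | intermediate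
25 | 8α,14-epoxy-4β,9α,10α-trihydroxydaucan-6α-yl 3-methylbutanoate | CC(C)CC(=O)O[C@H]1C[C@]2(CO2)[C@@H](O)[C@@H](O)[C@@]2(C)CC[C@@](O)(C(C)C)[C@H]12 | target

Total step count: 15. Longest linear sequence: 15 steps (1 → 25).

Steps most likely to fail

Step 6. The rhodium carbene may be diverted before it adds to the arene: 1,2-hydride shift from the C1 methyl to an enone, insertion into the tertiary C–H bond of the isopropyl group, or slow addition because the bridging ring compresses the tether. The fallback gives up the bridging ring and uses open-chain substrates of the class for which the reaction is established; it sets out from 6 and comes back at 16. MeI/K2CO3 gives the aryl methyl ether F1, and TESOTf/2,6-lutidine the triethylsilyl ether F2. NaIO4 with catalytic KMnO4 (Lemieux–von Rudloff) cleaves the allyl group to the acid F3. Isobutyl chloroformate gives the mixed anhydride F4, and diazoethane the diazoketone F5. Rh2(OAc)4 should then give, through the norcaradiene F6, the azulenone F7; facial control now rests on 1,3-allylic strain (the silyloxy oxygen eclipses the ortho methoxy group, isopropyl lies anti to the carbene). Wolff–Kishner reduction as in step 7, through the silyl hydrazone F8, gives the triene F9, and aqueous HCl in THF hydrolyses the methyl enol ether and the silyl ether to 16.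

Step 11. Enolization may occur at the wrong site (C5–H, with loss of the C5 configuration, or C9–H), the C4 alkoxide may undergo retro-aldol cleavage before the ketone is enolized, or the product may slip back into conjugation on quenching. The fallback moves the double bond by oxidation and reductive transposition; it sets out from 18 and comes back at 23. Me4NBH(OAc)3 reduces the enone 1,2 under direction of the C4 hydroxyl to the allylic alcohol F10, and isovaleryl chloride gives the ester F11. Catalytic SeO2 with tBuOOH hydroxylates the C14 methyl to the primary allylic alcohol F12. Mitsunobu reaction with 2-nitrobenzenesulfonylhydrazide (PPh3, diethyl azodicarboxylate) gives the sulfonylhydrazine F13, which on warming loses sulfinic acid to the allylic diazene F14; retro-ene loss of N2 puts hydrogen on C7 and the double bond at C8=C14, giving 23.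

Step 7. Hydrazone formation at the hindered, doubly neopentyl C2 ketone may stall, tert-butoxide may open the cyclic silyl enol ether, or the triene may isomerize under hot base. The fallback removes the C2 oxygen later by a radical route, at a stage where C1 no longer carries vinyl groups that a C2 radical could migrate into; it sets out from 13 and comes back at 18. NaBH4 reduces the ketone to the C2 alcohol F15 (epimer mixture, of no consequence). HF·pyridine gives the dihydroxy dienone F16, OsO4/NMO the tetraol F17, and 2,2-dimethoxypropane/PPTS the acetonide F18. Thiocarbonyldiimidazole acylates only the secondary C2 hydroxyl to the imidazole thiocarbamate F19, and Bu3SnH with azobisisobutyronitrile in toluene at 90 °C (Barton–McCombie) gives 18.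

Further compounds
F1 | step 6 | (3R)-3-(2-methoxy-4-methylphenyl)-2-methylhex-5-en-3-ol | C=CC[C@@](O)(C(C)C)c1ccc(C)cc1OC
F2 | step 6 | triethyl{[(3R)-3-(2-methoxy-4-methylphenyl)-2-methylhex-5-en-3-yl]oxy}silane | C=CC[C@@](O[Si](CC)(CC)CC)(C(C)C)c1ccc(C)cc1OC
F3 | step 6 | (3R)-3-(2-methoxy-4-methylphenyl)-4-methyl-3-(triethylsilyloxy)pentanoic acid | OC(=O)C[C@@](O[Si](CC)(CC)CC)(C(C)C)c1ccc(C)cc1OC
F4 | step 6 | mixed anhydride of F3 with isobutyl hydrogen carbonate | CC(C)COC(=O)OC(=O)C[C@@](O[Si](CC)(CC)CC)(C(C)C)c1ccc(C)cc1OC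
F5 | step 6 | (5R)-2-diazo-5-(2-methoxy-4-methylphenyl)-6-methyl-5-(triethylsilyloxy)heptan-3-one | CC(=[N+]=[N-])C(=O)C[C@@](O[Si](CC)(CC)CC)(C(C)C)c1ccc(C)cc1OC
F6 | step 6 | norcaradiene valence tautomer of F7 | C[C@]12C(=O)C[C@@](O[Si](CC)(CC)CC)(C(C)C)[C@]14C(OC)=CC(C)=C[C@H]24
F7 | step 6 | 6-methoxy-4β-(triethylsilyloxy)dauca-5,7,9-trien-2-one | C[C@]12C(=O)C[C@@](O[Si](CC)(CC)CC)(C(C)C)C1=C(OC)C=C(C)C=C2
F8 | step 6 | N-(tert-butyldimethylsilyl)hydrazone of F7 at C2 | C[C@]12C(=NN[Si](C)(C)C(C)(C)C)C[C@@](O[Si](CC)(CC)CC)(C(C)C)C1=C(OC)C=C(C)C=C2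
F9 | step 6 | 6-methoxy-4β-(triethylsilyloxy)dauca-5,7,9-triene | C[C@]12CC[C@@](O[Si](CC)(CC)CC)(C(C)C)C1=C(OC)C=C(C)C=C2
F10 | step 11 | 9α,10α-(isopropylidenedioxy)dauc-7-ene-4β,6α-diol | O[C@H]1C=C(C)[C@H]3OC(C)(C)O[C@H]3[C@@]2(C)CC[C@@](O)(C(C)C)[C@H]12
F11 | step 11 | 4β-hydroxy-9α,10α-(isopropylidenedioxy)dauc-7-en-6α-yl 3-methylbutanoate | CC(C)CC(=O)O[C@H]1C=C(C)[C@H]3OC(C)(C)O[C@H]3[C@@]2(C)CC[C@@](O)(C(C)C)[C@H]12
F12 | step 11 | 4β,14-dihydroxy-9α,10α-(isopropylidenedioxy)dauc-7-en-6α-yl 3-methylbutanoate | CC(C)CC(=O)O[C@H]1C=C(CO)[C@H]3OC(C)(C)O[C@H]3[C@@]2(C)CC[C@@](O)(C(C)C)[C@H]12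
F13 | step 11 | N-(C14-alkyl)-N-(2-nitrobenzenesulfonyl)hydrazine from F12 | CC(C)CC(=O)O[C@H]1C=C(CN(N)S(=O)(=O)c4ccccc4[N+](=O)[O-])[C@H]3OC(C)(C)O[C@H]3[C@@]2(C)CC[C@@](O)(C(C)C)[C@H]12
F14 | step 11 | allylic C14 diazene from F13 | CC(C)CC(=O)O[C@H]1C=C(CN=N)[C@H]3OC(C)(C)O[C@H]3[C@@]2(C)CC[C@@](O)(C(C)C)[C@H]12
F15 | step 7 | 4β,6-(di-tert-butylsilanediyldioxy)dauca-5,7,9-trien-2-ol (C2 epimers) | C[C@]12C(O)C[C@](C(C)C)(O[Si](C(C)(C)C)(C(C)(C)C)O3)C1=C3C=C(C)C=C2
F16 | step 7 | 2,4β-dihydroxydauca-7,9-dien-6-one (C2 epimers) | O=C1C=C(C)C=C[C@@]2(C)C(O)C[C@@](O)(C(C)C)[C@H]12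
F17 | step 7 | 2,4β,9α,10α-tetrahydroxydauc-7-en-6-one (C2 epimers) | O=C1C=C(C)[C@@H](O)[C@@H](O)[C@@]2(C)C(O)C[C@@](O)(C(C)C)[C@H]12
F18 | step 7 | 2,4β-dihydroxy-9α,10α-(isopropylidenedioxy)dauc-7-en-6-one (C2 epimers) | O=C1C=C(C)[C@H]3OC(C)(C)O[C@H]3[C@@]2(C)C(O)C[C@@](O)(C(C)C)[C@H]12
F19 | step 7 | O-(C2) 1H-imidazole-1-carbothioate of F18 | O=C1C=C(C)[C@H]3OC(C)(C)O[C@H]3[C@@]2(C)C(OC(=S)n4ccnc4)C[C@@](O)(C(C)C)[C@H]12
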